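The numbers in the tables were computed from invented constants, noise included.

The meeting opened on the cedar run: its starting material read 0 % at the first reading, after 2.50 h, and its target then stayed flat, while the larch run, with more protic impurity, went flat at a lower level.

| setting | cedar | larch | flask |
|---|---|---|---|
| starting material | 0.15 M | 0.15 M | 0.15 M |
| reagent | 0.12 M | 0.12 M | 0.120 M |
| protic impurity | 0.10 M | 0.17 M | 0.0750 M |
| remark | run made earlier | run made earlier |  |
| time |  |  | 10 h |

| run | time / h | starting material / % | target / % |
|---|---|---|---|
| cedar | 2.50 | 0 | 47 |
| cedar | 5.00 | 2 | 48 |
| cedar | 8.00 | 0 | 46 |
| cedar | 10.0 | 0 | 46 |
| cedar | 12.0 | 3 | 51 |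
| larch | 1.00 | 2 | 34 |
| larch | 2.00 | 0 | 34 |
| larch | 3.00 | 2 | 29 |
| larch | 6.00 | 3 | 32 |
| larch | 12.0 | 0 | 31 |

(standard deviation of a reading: 2 percentage points)

- the state of affairs at 10 h: stopped, and by what, or still going (forward and back rates have come level / it is still moving / all of the starting material has reacted)
- how much of the starting material has reacted by 10 h
- how much target there is at 10 h, in percent of the starting material charged

- the reaction counts as stopped when no species that holds the starting material changes by six tenths of a point or more over the second half of the time

The first speaker argued that, with both runs flat within the scatter, the question was how the starting material had split. She supposed a path to target first order in starting material, against a one-for-one quench by protic impurity. Dividing the two rates cancels [starting material], so target formed equals a constant times the ln of [protic impurity] charged over [protic impurity] left. The second speaker objected that reagent stood at 0.12 M in both runs and stands at 0.120 M in the flask, so these readings cannot test its part; the rule leaves it out as a supposition.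

They then averaged the flat readings. Cedar gave 0.0714 M of target, and the balance left 0.0214 M of protic impurity. Larch gave 0.0480 M and left 0.0680 M. The constant read 0.0463 M from cedar and 0.0524 M from larch. Their mean is the split concentration, the target formed per unit fall in ln[protic impurity], a selectivity factor with the units of concentration: 0.0493 M.

For the flask, the first speaker took the large term first: with its impurity fully quenched, target equals the difference of the charges, 0.0750 M. The small term is the impurity left, each unit of it a unit of starting material spared. The rule puts it at 0.0164 M, and feeding that correction back lowers it to 0.0123 M, less than the large term. Our reckoning for the flask is therefore 0.0873 M of target, or 58.2 %, with conversion complete by 10 h, as the readings of both runs suggest.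

The forecast, with the starting material “consumed by reagent and impurity in parallel”, was that all of the starting material has reacted, at 100 % conversion and 56 % target. The flask gives: all of the starting material has reacted, 100 % conversion, 59.2 % target.

    starting material ⇌ intermediate A (K = 0.161, k = 0.0654 s⁻¹)
    starting material → intermediate B (k = 0.00403 s⁻¹)
    intermediate B → target (k = 0.0122 s⁻¹)
    intermediate A → intermediate B (k = 0.0169 s⁻¹)
    2 reagent → self-condensation product (k = 0.0334 M⁻¹ s⁻¹)
    starting material + protic impurity → quenched substrate (k = 0.127 M⁻¹ s⁻¹)

The flask kept 18 % of its protic impurity, 0.0137 M against the 0.0123 M reckoned. In the neighbour flask charged with 0.30 M of protic impurity, the large term is the excess of impurity over starting material, 0.150 M, and the small term is the target itself. The rule gives 0.0342 M at first, and the same feedback lowers this to 0.0257 M, less than the large term, or 17.2 % of the starting material charged. That neighbour flask reads 18.3 % of target, with 59 % of its protic impurity left.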